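**Plan** (C1 = lactone carbonyl, C7 = lactone carbinol, C8–C10 = cyclopropane with C9 the CH2, C11–C22 = side chain)
1. Cuts, in retrosynthetic order: C11–C12 (alkenylzinc + aldehyde); the C9 methylene (cyclopropanation of a C8=C10 allylic alcohol); the ring O–C1 bond by retro-Baeyer–Villiger; then C2–C3 and C6–C7 together.
2. Enabling feature: in the oxocan-2-one the four methylenes C3–C6 bridge the acetate carbon C2 and the carbinol carbon C7, and the ring oxygen lies between C7 and C1. Without that oxygen the ring is a 2-substituted cyclohept-4-enone, i.e. butadiene (C3–C6) plus a C2–C1–C7 oxyallyl unit, delivered as a rhodium siloxyvinylcarbenoid.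
3. Forward: a formal [4+3] builds the carbocycle C1–C7. The helpers (C4=C5, the ester on C2, the enol silane at C1, the carbocycle itself) are removed by hydrogenation, acidolysis/decarboxylation and Baeyer–Villiger ring expansion to the eight-membered lactone. The C8 handle then becomes enal, cyclopropane and C11 aldehyde, and the C12–C22 alkyne is joined last.
4. Stereochemistry: C7 from the chiral dirhodium catalyst (relayed through the boat Cope shift, retained in the Baeyer–Villiger migration); C8/C10 from the dioxaborolane-controlled Simmons–Smith reaction; C14 from transfer hydrogenation of an ynone; C11 from ligand-controlled alkenylzinc addition; 16Z,19Z bought with nonadienol; 12E from syn-hydroboration.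

Key step: step 4

Assumption: Rh2(S-PTAD)4 (dirhodium tetrakis[(S)-(1-adamantyl)(N-phthalimido)acetate]) is taken to give cyclopropane (1R,2S)-8 and hence (3R)-9; should the sense be the reverse, Rh2(R-PTAD)4 is used and nothing else changes.

**Step 1**
Reactants: 1 tert-butyl acetoacetate; 2 benzyl chloromethyl ether
Product: 4 tert-butyl 5-(benzyloxy)-3-oxopentanoate, via acetoacetate dianion 3 (not isolated)
Conditions: NaH, THF, 0 °C; n-BuLi, 0 °C; then 2, −20 °C → rt
Reagents that add atoms: none
Why: γ-Alkylation of the acetoacetate dianion (Weiler dianion alkylation) should occur only at the more basic terminal carbanion, attaching the future C8 as a benzyl-protected hydroxymethyl group to the future C7.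

**Step 2**
Reactants: 4 tert-butyl 5-(benzyloxy)-3-oxopentanoate
Product: 5 tert-butyl 5-(benzyloxy)-2-diazo-3-oxopentanoate
Conditions: p-ABSA, Et3N, MeCN, 0 °C → rt
Reagents that add atoms: 4-acetamidobenzenesulfonyl azide (p-ABSA), CC(=O)Nc1ccc(cc1)S(=O)(=O)N=[N+]=[N-]
Why: Regitz diazo transfer to the doubly activated methylene of a β-keto ester is routine and leaves the benzyl ether untouched.

**Step 3**
Reactants: 5 tert-butyl 5-(benzyloxy)-2-diazo-3-oxopentanoate
Product: 6 tert-butyl (3Z)-5-(benzyloxy)-3-[(tert-butyldimethylsilyl)oxy]-2-diazopent-3-enoate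
Conditions: TBSOTf, Et3N, CH2Cl2, 0 °C
Reagents that add atoms: tert-butyldimethylsilyl triflate, CC(C)(C)[Si](C)(C)OS(=O)(=O)C(F)(F)F
Why: Soft enolisation and O-silylation of the diazo ketone toward its only enolisable side should give the siloxyvinyldiazoacetate as the Z enol ether (oxygen and CH2OBn cis), the geometry that avoids allylic strain with the diazoester unit.

**Step 4**
Reactants: 6 tert-butyl (3Z)-5-(benzyloxy)-3-[(tert-butyldimethylsilyl)oxy]-2-diazopent-3-enoate; 7 buta-1,3-diene
Product: 9 tert-butyl (3R)-3-[(benzyloxy)methyl]-2-[(tert-butyldimethylsilyl)oxy]cyclohepta-1,5-diene-1-carboxylate, via cis-divinylcyclopropane 8 (not isolated)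
Conditions: Rh2(S-PTAD)4 (1 mol %), 7 (5 equiv, condensed), hexanes, sealed vessel, −30 °C → rt, slow addition of 6
Reagents that add atoms: none
Why: The dirhodium tetracarboxylate decomposes 6 to a donor/acceptor vinylcarbenoid that cyclopropanates one double bond of 7 (forming C2–C3 and, transiently, C2–C4), with the second vinyl group of the diene placed cis to the siloxyvinyl group as is general for such carbenoids, to give cis-divinylcyclopropane 8. Intermediate 8 then undergoes a [3,3] Cope rearrangement through the boat transition state open only to the cis isomer, which breaks C2–C4 and forms C6–C7, so the net event is a formal [4+3] cycloaddition; the tandem cyclopropanation/Cope reaction of vinyldiazoacetates with dienes is the direct precedent. The three-membered ring is closed by [2+1] carbene transfer and the seven-membered ring by sigmatropic ring expansion of that cyclopropane (3 → 7), leaving C1=C2 as the enol silane and C4=C5 as a cis ring alkene. The only stereocentre that survives, C7, is set by the chiral carboxylate ligands, which fix the absolute configuration of 8, and by the Z enol-ether geometry, which places CH2OBn outside in the boat so that (1R,2S)-8 can only give (3R)-9. The step needs cyclopropanation in preference to carbene dimerisation or C–H insertion (slow addition of 6 into excess 7; the Z geometry holds the benzyl ether away from the carbenoid carbon) and high enantioselectivity, while regiochemistry is not at issue because 7 is symmetrical.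

**Step 5**
Reactants: 9 tert-butyl (3R)-3-[(benzyloxy)methyl]-2-[(tert-butyldimethylsilyl)oxy]cyclohepta-1,5-diene-1-carboxylate
Product: 10 tert-butyl (3R)-3-[(benzyloxy)methyl]-2-[(tert-butyldimethylsilyl)oxy]cyclohept-1-ene-1-carboxylate
Conditions: H2 (1 atm), RhCl(PPh3)3 (5 mol %), benzene, rt
Reagents that add atoms: none
Why: Homogeneous hydrogenation with RhCl(PPh3)3 should saturate the cis-disubstituted C4=C5 alkene while the tetrasubstituted push–pull enol ether and the benzyl ether are left alone.

**Step 6**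
Reactants: 10 tert-butyl (3R)-3-[(benzyloxy)methyl]-2-[(tert-butyldimethylsilyl)oxy]cyclohept-1-ene-1-carboxylate
Product: 12 (2R)-2-[(benzyloxy)methyl]cycloheptan-1-one, via β-keto acid 11 (not isolated)
Conditions: TFA/CH2Cl2/H2O (20:80:1), 0 °C → rt; evaporate; toluene, 60 °C
Reagents that add atoms: none
Why: Acidolysis of the tert-butyl ester and the enol silane should give β-keto acid 11, which loses CO2 on gentle warming (β-keto acid decarboxylation) with enolisation confined to the C2 side, so that C7 keeps its configuration if acid exposure is kept short.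

**Step 7**
Reactants: 12 (2R)-2-[(benzyloxy)methyl]cycloheptan-1-one
Product: 13 (8R)-8-[(benzyloxy)methyl]oxocan-2-one
Conditions: mCPBA, NaHCO3, CH2Cl2, rt
Reagents that add atoms: meta-chloroperoxybenzoic acid (mCPBA), OOC(=O)c1cccc(Cl)c1
Why: In the Baeyer–Villiger oxidation the more substituted α-carbon C7 should migrate with retention of configuration, inserting oxygen between C1 and C7 and expanding the cycloheptanone to the eight-membered lactone, as in known cycloheptanone-to-oxocanone ring expansions.

**Step 8**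
Reactants: 13 (8R)-8-[(benzyloxy)methyl]oxocan-2-one
Product: 14 (8R)-8-(hydroxymethyl)oxocan-2-one
Conditions: H2 (1 atm), Pd(OH)2/C, EtOAc, rt
Reagents that add atoms: none
Why: Hydrogenolysis of the benzyl ether is safe at this stage because no alkene is present and the lactone is inert.

**Step 9**
Reactants: 14 (8R)-8-(hydroxymethyl)oxocan-2-one
Product: 15 (2R)-8-oxooxocane-2-carbaldehyde
Conditions: Dess–Martin periodinane, NaHCO3, CH2Cl2, 0 °C → rt
Reagents that add atoms: none
Why: Buffered Dess–Martin oxidation should give the α-acyloxy aldehyde without epimerising C7, and the aldehyde is used at once.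

**Step 10**
Reactants: 15 (2R)-8-oxooxocane-2-carbaldehyde; 16 (triphenylphosphoranylidene)acetaldehyde
Product: 17 (2E)-3-[(2R)-8-oxooxocan-2-yl]prop-2-enal
Conditions: toluene, rt → 40 °C
Reagents that add atoms: none
Why: Wittig olefination with the stabilised, non-basic ylide should give the E enal (C8=C10, with C11 as the aldehyde) without touching the lactone or C7.

**Step 11**
Reactants: 17 (2E)-3-[(2R)-8-oxooxocan-2-yl]prop-2-enal
Product: 18 (8R)-8-[(1E)-3-hydroxyprop-1-en-1-yl]oxocan-2-one
Conditions: NaBH4, CeCl3·7H2O, MeOH, −40 °C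
Reagents that add atoms: none
Why: Luche reduction should reduce the enal 1,2-selectively to the allylic alcohol at a temperature at which the lactone is not attacked.

**Step 12**
Reactants: 18 (8R)-8-[(1E)-3-hydroxyprop-1-en-1-yl]oxocan-2-one
Product: 19 (8R)-8-[(1R,2R)-2-(hydroxymethyl)cyclopropyl]oxocan-2-one
Conditions: Et2Zn, CH2I2, DME, CH2Cl2, −10 °C (Zn(CH2I)2·DME); then 18 and (4S,5S)-2-butyl-N,N,N',N'-tetramethyl-1,3,2-dioxaborolane-4,5-dicarboxamide (1.2 equiv), 0 °C → rt
Reagents that add atoms: diiodomethane, ICI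
Why: Charette's dioxaborolane-directed Simmons–Smith cyclopropanation delivers CH2 (C9) stereospecifically to the E alkene from the face set by the ligand, and the (4S,5S) ligand should give the (R,R) cyclopropane (C8, C10) by analogy with cinnamyl alcohol, for which the (4R,5R) ligand gives the (S,S) product.

**Step 13**
Reactants: 19 (8R)-8-[(1R,2R)-2-(hydroxymethyl)cyclopropyl]oxocan-2-one
Product: 20 (1R,2R)-2-[(2R)-8-oxooxocan-2-yl]cyclopropane-1-carbaldehyde
Conditions: Dess–Martin periodinane, NaHCO3, CH2Cl2, rt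
Reagents that add atoms: none
Why: Dess–Martin oxidation of the cyclopropylmethanol should give the configurationally stable trans-cyclopropanecarbaldehyde (C11).

**Step 14**
Reactants: 21 (3Z,6Z)-nona-3,6-dien-1-ol
Product: 22 (3Z,6Z)-nona-3,6-dienal
Conditions: Dess–Martin periodinane, NaHCO3, CH2Cl2, 0 °C; used crude
Reagents that add atoms: none
Why: Buffered Dess–Martin oxidation should give the β,γ-unsaturated aldehyde without moving the skipped Z,Z-diene into conjugation, provided the product is not chromatographed.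

**Step 15**
Reactants: 22 (3Z,6Z)-nona-3,6-dienal; 23 ethynyl(trimethyl)silane
Product: 25 (5Z,8Z)-1-(trimethylsilyl)undeca-5,8-dien-1-yn-3-ol (racemic), via lithium acetylide 24 (not isolated)
Conditions: 23, n-BuLi, THF, −78 °C; then 22, −78 °C
Reagents that add atoms: none
Why: 1,2-Addition of the lithium acetylide at −78 °C should outrun enolisation of the aldehyde and forms the C13–C14 bond.

**Step 16**
Reactants: 25 (5Z,8Z)-1-(trimethylsilyl)undeca-5,8-dien-1-yn-3-ol
Product: 26 (5Z,8Z)-1-(trimethylsilyl)undeca-5,8-dien-1-yn-3-one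
Conditions: Dess–Martin periodinane, NaHCO3, CH2Cl2, 0 °C
Reagents that add atoms: none
Why: Dess–Martin oxidation under buffered, non-basic conditions should give the ynone while the doubly activated C15 methylene is not deprotonated.

**Step 17**
Reactants: 26 (5Z,8Z)-1-(trimethylsilyl)undeca-5,8-dien-1-yn-3-one
Product: 27 (3S,5Z,8Z)-1-(trimethylsilyl)undeca-5,8-dien-1-yn-3-ol
Conditions: Ru[(S,S)-TsDPEN](p-cymene) (1 mol %), i-PrOH, rt
Reagents that add atoms: none
Why: Noyori asymmetric transfer hydrogenation of alkynyl ketones with the base-free (S,S) amido complex should give the (S) propargylic alcohol (C14), the alkynyl group taking the place of the aryl group of acetophenone in the usual model.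

**Step 18**
Reactants: 27 (3S,5Z,8Z)-1-(trimethylsilyl)undeca-5,8-dien-1-yn-3-ol
Product: 28 tert-butyl(dimethyl){[(3S,5Z,8Z)-1-(trimethylsilyl)undeca-5,8-dien-1-yn-3-yl]oxy}silane
Conditions: TBSCl, imidazole, DMF, rt
Reagents that add atoms: tert-butyldimethylsilyl chloride, CC(C)(C)[Si](C)(C)Cl
Why: Standard silylation protects the C14 hydroxyl for the organometallic steps that follow.

**Step 19**
Reactants: 28 tert-butyl(dimethyl){[(3S,5Z,8Z)-1-(trimethylsilyl)undeca-5,8-dien-1-yn-3-yl]oxy}silane
Product: 29 tert-butyl(dimethyl)[(3S,5Z,8Z)-undeca-5,8-dien-1-yn-3-yloxy]silane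
Conditions: K2CO3 (0.2 equiv), MeOH, 0 °C → rt
Reagents that add atoms: none
Why: Methanolysis removes the alkynyl C–Si group selectively, since the O–Si bond of the TBS ether is far more hindered.

**Step 20**
Reactants: 29 tert-butyl(dimethyl)[(3S,5Z,8Z)-undeca-5,8-dien-1-yn-3-yloxy]silane; 20 (1R,2R)-2-[(2R)-8-oxooxocan-2-yl]cyclopropane-1-carbaldehyde
Product: 32 (8R)-8-[(1R,2R)-2-[(1S,2E,4S,6Z,9Z)-4-[(tert-butyldimethylsilyl)oxy]-1-hydroxydodeca-2,6,9-trien-1-yl]cyclopropyl]oxocan-2-one, via alkenylborane 30 (not isolated), via alkenylzinc 31 (not isolated)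
Conditions: 29, Cy2BH (1.0 equiv), toluene, 0 °C → rt; Me2Zn, −78 °C; (−)-MIB (10 mol %), then 20, −20 → 0 °C; aq NH4Cl
Reagents that add atoms: none
Why: Syn-hydroboration of the terminal alkyne (much faster than attack on the internal Z alkenes) fixes the 12E geometry, boron-to-zinc exchange gives an alkenylzinc that tolerates the lactone, and the amino alcohol (−)-MIB should direct it to the Si face of the aldehyde (Oppolzer–Walsh alkenylzinc addition), which corresponds to 11S.

**Step 21**
Reactants: 32 (8R)-8-[(1R,2R)-2-[(1S,2E,4S,6Z,9Z)-4-[(tert-butyldimethylsilyl)oxy]-1-hydroxydodeca-2,6,9-trien-1-yl]cyclopropyl]oxocan-2-one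
Product: 33 (8R)-8-[(1R,2R)-2-[(1S,2E,4S,6Z,9Z)-1,4-dihydroxydodeca-2,6,9-trien-1-yl]cyclopropyl]oxocan-2-one (target)
Conditions: HF·pyridine, pyridine, THF, 0 °C → rt
Reagents that add atoms: none
Why: Buffered fluoride desilylation should free the C14 hydroxyl without ionising the allylic diol, opening the lactone or moving the skipped diene.

**Compound list**
1 | tert-butyl acetoacetate | CC(=O)CC(=O)OC(C)(C)C | starting material
2 | benzyl chloromethyl ether | ClCOCc1ccccc1 | starting material
3 | sodium lithium dianion (bis-enolate) of tert-butyl acetoacetate | [Na+].[Li+].C=C([O-])C=C([O-])OC(C)(C)C | intermediate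
4 | tert-butyl 5-(benzyloxy)-3-oxopentanoate | O=C(CCOCc1ccccc1)CC(=O)OC(C)(C)C | intermediate
5 | tert-butyl 5-(benzyloxy)-2-diazo-3-oxopentanoate | O=C(CCOCc1ccccc1)C(=[N+]=[N-])C(=O)OC(C)(C)C | intermediate
6 | tert-butyl (3Z)-5-(benzyloxy)-3-[(tert-butyldimethylsilyl)oxy]-2-diazopent-3-enoate | [N-]=[N+]=C(C(=O)OC(C)(C)C)/C(O[Si](C)(C)C(C)(C)C)=C/COCc1ccccc1 | intermediate
7 | buta-1,3-diene | C=CC=C | starting material
8 | tert-butyl (1R,2S)-1-[(1Z)-3-(benzyloxy)-1-[(tert-butyldimethylsilyl)oxy]prop-1-en-1-yl]-2-ethenylcyclopropane-1-carboxylate | C=C[C@@H]1C[C@]1(C(=O)OC(C)(C)C)/C(O[Si](C)(C)C(C)(C)C)=C/COCc1ccccc1 | intermediate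
9 | tert-butyl (3R)-3-[(benzyloxy)methyl]-2-[(tert-butyldimethylsilyl)oxy]cyclohepta-1,5-diene-1-carboxylate | CC(C)(C)OC(=O)C1=C(O[Si](C)(C)C(C)(C)C)[C@@H](COCc2ccccc2)CC=CC1 | intermediate
10 | tert-butyl (3R)-3-[(benzyloxy)methyl]-2-[(tert-butyldimethylsilyl)oxy]cyclohept-1-ene-1-carboxylate | CC(C)(C)OC(=O)C1=C(O[Si](C)(C)C(C)(C)C)[C@@H](COCc2ccccc2)CCCC1 | intermediate
11 | (3R)-3-[(benzyloxy)methyl]-2-oxocycloheptane-1-carboxylic acid (C1 epimers) | OC(=O)C1CCCC[C@H](COCc2ccccc2)C1=O | intermediate
12 | (2R)-2-[(benzyloxy)methyl]cycloheptan-1-one | O=C1CCCCC[C@@H]1COCc1ccccc1 | intermediate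
13 | (8R)-8-[(benzyloxy)methyl]oxocan-2-one | O=C1CCCCC[C@H](COCc2ccccc2)O1 | intermediate
14 | (8R)-8-(hydroxymethyl)oxocan-2-one | O=C1CCCCC[C@H](CO)O1 | intermediate
15 | (2R)-8-oxooxocane-2-carbaldehyde | O=C1CCCCC[C@H](C=O)O1 | intermediate
16 | (triphenylphosphoranylidene)acetaldehyde | O=CC=P(c1ccccc1)(c1ccccc1)c1ccccc1 | starting material
17 | (2E)-3-[(2R)-8-oxooxocan-2-yl]prop-2-enal | O=C1CCCCC[C@H](/C=C/C=O)O1 | intermediate
18 | (8R)-8-[(1E)-3-hydroxyprop-1-en-1-yl]oxocan-2-one | O=C1CCCCC[C@H](/C=C/CO)O1 | intermediate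
19 | (8R)-8-[(1R,2R)-2-(hydroxymethyl)cyclopropyl]oxocan-2-one | OC[C@@H]1C[C@H]1[C@H]1CCCCCC(=O)O1 | intermediate
20 | (1R,2R)-2-[(2R)-8-oxooxocan-2-yl]cyclopropane-1-carbaldehyde | O=C[C@@H]1C[C@H]1[C@H]1CCCCCC(=O)O1 | intermediate
21 | (3Z,6Z)-nona-3,6-dien-1-ol | CC/C=C\C/C=C\CCO | starting material
22 | (3Z,6Z)-nona-3,6-dienal | CC/C=C\C/C=C\CC=O | intermediate
23 | ethynyl(trimethyl)silane | C#C[Si](C)(C)C | starting material
24 | lithium (trimethylsilyl)acetylide | [Li+].[C-]#C[Si](C)(C)C | intermediate
25 | (5Z,8Z)-1-(trimethylsilyl)undeca-5,8-dien-1-yn-3-ol (racemic) | CC/C=C\C/C=C\CC(O)C#C[Si](C)(C)C | intermediate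
26 | (5Z,8Z)-1-(trimethylsilyl)undeca-5,8-dien-1-yn-3-one | CC/C=C\C/C=C\CC(=O)C#C[Si](C)(C)C | intermediate
27 | (3S,5Z,8Z)-1-(trimethylsilyl)undeca-5,8-dien-1-yn-3-ol | CC/C=C\C/C=C\C[C@H](O)C#C[Si](C)(C)C | intermediate
28 | tert-butyl(dimethyl){[(3S,5Z,8Z)-1-(trimethylsilyl)undeca-5,8-dien-1-yn-3-yl]oxy}silane | CC/C=C\C/C=C\C[C@H](O[Si](C)(C)C(C)(C)C)C#C[Si](C)(C)C | intermediate
29 | tert-butyl(dimethyl)[(3S,5Z,8Z)-undeca-5,8-dien-1-yn-3-yloxy]silane | CC/C=C\C/C=C\C[C@H](O[Si](C)(C)C(C)(C)C)C#C | intermediate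
30 | [(1E,3S,5Z,8Z)-3-[(tert-butyldimethylsilyl)oxy]undeca-1,5,8-trien-1-yl]dicyclohexylborane | CC/C=C\C/C=C\C[C@H](O[Si](C)(C)C(C)(C)C)/C=C/B(C1CCCCC1)C1CCCCC1 | intermediate
31 | [(1E,3S,5Z,8Z)-3-[(tert-butyldimethylsilyl)oxy]undeca-1,5,8-trien-1-yl](methyl)zinc | CC/C=C\C/C=C\C[C@H](O[Si](C)(C)C(C)(C)C)/C=C/[Zn]C | intermediate
32 | (8R)-8-[(1R,2R)-2-[(1S,2E,4S,6Z,9Z)-4-[(tert-butyldimethylsilyl)oxy]-1-hydroxydodeca-2,6,9-trien-1-yl]cyclopropyl]oxocan-2-one | CC/C=C\C/C=C\C[C@H](O[Si](C)(C)C(C)(C)C)/C=C/[C@H](O)[C@@H]1C[C@H]1[C@H]1CCCCCC(=O)O1 | intermediate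
33 | (8R)-8-[(1R,2R)-2-[(1S,2E,4S,6Z,9Z)-1,4-dihydroxydodeca-2,6,9-trien-1-yl]cyclopropyl]oxocan-2-one | CC/C=C\C/C=C\C[C@H](O)/C=C/[C@H](O)[C@@H]1C[C@H]1[C@H]1CCCCCC(=O)O1 | target

**Step count:** 21 steps in total. Longest linear sequence: 15 steps (steps 1–13, then 20 and 21); the side-chain alkyne takes steps 14–19.

**Steps most likely to fail**

Step 4. The carbenoid may be lost to dimerisation, or enantiofacial control in the cyclopropanation may be incomplete, which would erode the configuration at C7. The fallback builds the ring and C7 by auxiliary-controlled alkylation instead. It sets out from benzyl chloromethyl ether 2. Commercial cycloheptanone is condensed with (R)-1-amino-2-(methoxymethyl)pyrrolidine (RAMP; neat, 60 °C) to give the cycloheptanone RAMP hydrazone F1. F1 is deprotonated with LiN(i-Pr)2 (THF, 0 °C) and alkylated with 2 at −95 °C to give the α-(benzyloxymethyl) hydrazone F2. Cleavage with saturated aqueous oxalic acid/Et2O, which is free of epimerisation, should give ketone 12, where the route is rejoined before step 7.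

Step 17. The weakly basic ruthenium amide may move the skipped C16=C17 double bond into conjugation with the ynone before or during hydride transfer. The fallback avoids the ynone: it sets out from aldehyde 22 and alkyne 23 and joins them directly in a catalytic enantioselective alkynylation (Me2Zn with a ProPhenol ligand, or Et2Zn/Ti(OiPr)4/BINOL, using the ligand antipode that gives the 3S alcohol). This returns to the route at 27 and bypasses 25 and 26; the detour makes no new compound (F0).

Step 20. Hydroboration may compete at the skipped diene, and facial control at C11 may be incomplete in the mismatched sense. The fallback sets out from alkyne 29. Hydrozirconation and iodination (Cp2Zr(H)Cl, THF; then I2) should give the E vinyl iodide F3. Nozaki–Hiyama–Kishi coupling of F3 with aldehyde 20 (CrCl2, catalytic NiCl2, DMSO, rt) gives 32 together with its C11 epimer F4. After separation, F4 is inverted by Mitsunobu reaction (ClCH2CO2H, PPh3, DIAD, toluene, 0 °C) to the 11S chloroacetate F5. Cleavage of F5 with thiourea/NaHCO3 in EtOH returns to the route at 32.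

**Further compounds**
F1 | step 4 | (2R)-N-cycloheptylidene-2-(methoxymethyl)pyrrolidin-1-amine (cycloheptanone RAMP hydrazone) | COC[C@H]1CCCN1N=C1CCCCCC1
F2 | step 4 | (2R)-N-[(2S)-2-[(benzyloxy)methyl]cycloheptylidene]-2-(methoxymethyl)pyrrolidin-1-amine | COC[C@H]1CCCN1N=C1CCCCC[C@@H]1COCc1ccccc1
F0 | step 17 | none | none
F3 | step 20 | tert-butyl{[(1E,3S,5Z,8Z)-1-iodoundeca-1,5,8-trien-3-yl]oxy}dimethylsilane | CC/C=C\C/C=C\C[C@H](O[Si](C)(C)C(C)(C)C)/C=C/I
F4 | step 20 | (8R)-8-[(1R,2R)-2-[(1R,2E,4S,6Z,9Z)-4-[(tert-butyldimethylsilyl)oxy]-1-hydroxydodeca-2,6,9-trien-1-yl]cyclopropyl]oxocan-2-one (C11 epimer of 32) | CC/C=C\C/C=C\C[C@H](O[Si](C)(C)C(C)(C)C)/C=C/[C@@H](O)[C@@H]1C[C@H]1[C@H]1CCCCCC(=O)O1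
F5 | step 20 | (1S,2E,4S,6Z,9Z)-4-[(tert-butyldimethylsilyl)oxy]-1-[(1R,2R)-2-[(2R)-8-oxooxocan-2-yl]cyclopropyl]dodeca-2,6,9-trien-1-yl chloroacetate | CC/C=C\C/C=C\C[C@H](O[Si](C)(C)C(C)(C)C)/C=C/[C@H](OC(=O)CCl)[C@@H]1C[C@H]1[C@H]1CCCCCC(=O)O1
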